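The route rests on making the C8–O(4′) aryl ether bond last, by carbene insertion into a phenolic O–H bond and not by substitution at a lactate-derived centre. It exploits the position of C8 next to the C7 aryl ketone: C8 can be the carbene carbon of an achiral α-diazo ketone, and its base-labile C–H stereocentre can be written by catalyst-controlled protonation of the enol that the insertion passes through. In one base-free operation the key step joins the 3,4,5-trimethoxybenzoyl half to the guaiacyl ring and sets 8S. Its precursors, 2-diazo-1-(3,4,5-trimethoxyphenyl)propan-1-one and (E)-2-methoxy-4-(3-methoxyprop-1-enyl)phenol, are achiral and carry every other atom of the target.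

Key step: step 3

Remark: lignan numbering is used (C7 = ketone carbon, C8 = stereocentre, C9 = its methyl group, primed atoms on the guaiacyl ring and its side chain).
Remark: the spiro phosphoric acid is taken as whichever antipode protonates the Re face of C8; the sense of induction would be assigned in a trial run.

Step 1
Reactants: 1 3,4,5-trimethoxybenzoyl chloride; 2 N-ethyl-N-nitrosourea
Product: 4 2-diazo-1-(3,4,5-trimethoxyphenyl)propan-1-one, via diazoethane 3 (not isolated)
Conditions: 2, 40% aq KOH, Et2O, 0 °C, ethereal layer dried over KOH pellets; then 1, Et3N (1.1 equiv), Et2O/THF, −20 °C → rt; excess 3 purged with N2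
Reagents that add atoms: none
Why: Acylation of a diazoalkane by an acid chloride (first stage of the Arndt–Eistert sequence): the nucleophilic carbon of 3 adds to the aroyl chloride, which has no α-hydrogen and so cannot divert to a ketene, and triethylamine takes the proton from the acyl diazonium ion before chloride can displace N2, so that the disubstituted diazo ketone 4 should result; no stereocentre is formed.

Step 2
Reactants: 5 4-bromo-2-methoxyphenol; 6 (E)-2-(3-methoxyprop-1-en-1-yl)-4,4,5,5-tetramethyl-1,3,2-dioxaborolane
Product: 7 (E)-2-methoxy-4-(3-methoxyprop-1-en-1-yl)phenol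
Conditions: Pd(OAc)2 (2 mol%), SPhos (4 mol%), K2CO3 (3 equiv), dioxane/H2O 4:1, 80 °C; aq NH4Cl work-up
Reagents that add atoms: none
Why: Suzuki–Miyaura coupling: the bulky biaryl phosphine drives oxidative addition of the electron-rich bromophenoxide, the alkenyl boronate transmetalates and reductively eliminates with retention of the E geometry, and the free phenol and the allylic methyl ether are inert to the carbonate base; no stereocentre is formed.

Step 3
Reactants: 4 2-diazo-1-(3,4,5-trimethoxyphenyl)propan-1-one; 7 (E)-2-methoxy-4-(3-methoxyprop-1-en-1-yl)phenol
Product: 9 (S)-2-[2-methoxy-4-((E)-3-methoxyprop-1-en-1-yl)phenoxy]-1-(3,4,5-trimethoxyphenyl)propan-1-one (target), via 2-aryloxy enol 8 (not isolated)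
Conditions: Rh2(O2CCPh3)4 (1 mol%), STRIP [6,6′-bis(2,4,6-triisopropylphenyl)-1,1′-spirobiindane-7,7′-diyl hydrogen phosphate] (5 mol%, the enantiomer that gives the (S)-ketone), 7 (1.5 equiv), dry CH2Cl2, 0 °C, 4 added over 3 h by syringe pump; chromatography on silica without amine additive
Reagents that add atoms: none
Why: The dirhodium carboxylate takes N2 out of 4 to give an electrophilic rhodium keto-carbene, the phenolic oxygen of 7 adds to it, and the oxonium ylide leaves the metal as the achiral enol 8, which the spiro phosphoric acid tautomerizes as a bifunctional proton shuttle (P=O takes the enol O–H proton while P–OH hands a proton to C8). The reaction type is the enantioselective carbene O–H insertion, closest in kind to the phenol O–H insertions of α-alkyl-α-diazo carbonyl compounds and to the dirhodium/chiral phosphoric acid co-catalysed X–H insertions of α-diazo ketones. No ring is closed. The one new stereocentre, C8, is set under pure catalyst control: the acid should deliver the proton inside its chiral pocket to the Re face of C8 of 8 (the face on which OAr, C7 and CH3 run clockwise), which gives 8S. The step needs chemoselectivity for O–H insertion over cyclopropanation of the C7′=C8′ alkene, over ylide formation at the allylic C9′ methoxy oxygen with [2,3] shift, and over 1,2-hydride shift from the C9 methyl group; the acidic phenol traps the carbene by an irreversible proton transfer, the trans-1,2-disubstituted alkene is a poor partner for a carbenoid shielded by four triphenylacetate ligands, and slow addition of 4 to excess 7 at 0 °C disfavours the unimolecular hydride shift. As no base is present and no step follows, the enolizable C8–H centre should not be eroded.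

Compound list
1 | 3,4,5-trimethoxybenzoyl chloride | COc1cc(cc(OC)c1OC)C(=O)Cl | starting material
2 | N-ethyl-N-nitrosourea | CCN(N=O)C(N)=O | starting material
3 | diazoethane | CC=[N+]=[N-] | intermediate
4 | 2-diazo-1-(3,4,5-trimethoxyphenyl)propan-1-one | CC(=[N+]=[N-])C(=O)c1cc(OC)c(OC)c(OC)c1 | intermediate
5 | 4-bromo-2-methoxyphenol | COc1cc(Br)ccc1O | starting material
6 | (E)-2-(3-methoxyprop-1-en-1-yl)-4,4,5,5-tetramethyl-1,3,2-dioxaborolane | COC/C=C/B1OC(C)(C)C(C)(C)O1 | starting material
7 | (E)-2-methoxy-4-(3-methoxyprop-1-en-1-yl)phenol | COC/C=C/c1ccc(O)c(OC)c1 | intermediate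
8 | 2-[2-methoxy-4-((E)-3-methoxyprop-1-en-1-yl)phenoxy]-1-(3,4,5-trimethoxyphenyl)prop-1-en-1-ol (enol, C7=C8 geometry not defined, either isomer leads to 9) | COC/C=C/c1ccc(OC(C)=C(O)c2cc(OC)c(OC)c(OC)c2)c(OC)c1 | intermediate
9 | (S)-2-[2-methoxy-4-((E)-3-methoxyprop-1-en-1-yl)phenoxy]-1-(3,4,5-trimethoxyphenyl)propan-1-one | COC/C=C/c1ccc(O[C@@H](C)C(=O)c2cc(OC)c(OC)c(OC)c2)c(OC)c1 | target

Total step count: 3
Longest linear sequence: 2 (step 1 or step 2, then step 3)

Steps most likely to fail

1. Step 3. The rhodium carbene may be diverted before the phenol traps it, by cyclopropanation of the C7′=C8′ alkene, by ylide formation at the allylic methoxy oxygen followed by [2,3] shift, or by 1,2-hydride shift to the aryl vinyl ketone. The proton transfer to enol 8 may also be too weakly face-selective, because uncatalysed tautomerization competes or the ortho-methoxy group disturbs the fit in the acid pocket. The fallback gives up the insertion for a chiral-pool sequence and sets out from 7. A Mitsunobu reaction of 7 with ethyl (R)-lactate (PPh3, DIAD, THF, 0 °C → rt) should give, with inversion at the lactate carbon, ethyl (S)-2-[2-methoxy-4-((E)-3-methoxyprop-1-en-1-yl)phenoxy]propanoate F1. Ester–amide exchange with MeNH(OMe)·HCl and iPrMgCl (THF, −20 °C) should give the Weinreb amide (S)-N-methoxy-2-[2-methoxy-4-((E)-3-methoxyprop-1-en-1-yl)phenoxy]-N-methylpropanamide F2. Addition of commercial 3,4,5-trimethoxyphenylmagnesium bromide (THF, −40 → 0 °C, cold aq NH4Cl quench) should release the ketone from the chelated adduct only on work-up. The fallback comes back to the route at 9.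

2. Step 1. The volatile diazoalkane may be lost before it is acylated, and the acyl diazonium ion may be captured by chloride to give the α-chloro ketone instead of being deprotonated. The fallback installs the diazo group by diazo transfer and sets out from 1. Iron-catalysed acylation of ethylmagnesium bromide (Fe(acac)3 3 mol%, THF, −78 °C) should give 1-(3,4,5-trimethoxyphenyl)propan-1-one F3. Claisen trifluoroacetylation of its lithium enolate (LiHMDS, CF3CO2CH2CF3, THF, −78 °C) should give 4,4,4-trifluoro-2-methyl-1-(3,4,5-trimethoxyphenyl)butane-1,3-dione F4. Detrifluoroacetylative diazo transfer on crude F4 (4-acetamidobenzenesulfonyl azide, Et3N, H2O, MeCN, rt) comes back to the route at 4.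

3. Step 2. Protodeboronation of the alkenyl boronate may outpace transmetalation, and palladium hydride species may erode the E geometry or move the double bond towards the enol ether. The fallback forms the C7′=C8′ double bond by metathesis and sets out from 5. Suzuki–Miyaura vinylation of 5 with potassium vinyltrifluoroborate (PdCl2(dppf), K2CO3, THF/H2O, 70 °C) should give 2-methoxy-4-vinylphenol F5, which can also be bought. Cross-metathesis of F5 with excess allyl methyl ether (Hoveyda–Grubbs II catalyst 3 mol%, CH2Cl2, 40 °C, sealed vessel) should give the thermodynamically favoured E alkene and comes back to the route at 7.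

Further compounds
F1 | step 3 | ethyl (S)-2-[2-methoxy-4-((E)-3-methoxyprop-1-en-1-yl)phenoxy]propanoate | COC/C=C/c1ccc(O[C@@H](C)C(=O)OCC)c(OC)c1
F2 | step 3 | (S)-N-methoxy-2-[2-methoxy-4-((E)-3-methoxyprop-1-en-1-yl)phenoxy]-N-methylpropanamide | COC/C=C/c1ccc(O[C@@H](C)C(=O)N(C)OC)c(OC)c1
F3 | step 1 | 1-(3,4,5-trimethoxyphenyl)propan-1-one | CCC(=O)c1cc(OC)c(OC)c(OC)c1
F4 | step 1 | 4,4,4-trifluoro-2-methyl-1-(3,4,5-trimethoxyphenyl)butane-1,3-dione | CC(C(=O)C(F)(F)F)C(=O)c1cc(OC)c(OC)c(OC)c1
F5 | step 2 | 2-methoxy-4-vinylphenol | C=Cc1ccc(O)c(OC)c1
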